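Over the first hour of the earlier runs I watched target climb while side product followed it.

all flasks: free catalyst 1 mol%

| flask | starting material | second substrate | remark | time |
|---|---|---|---|---|
| Tuesday's | 0.10 M | 0.67 equiv | run made earlier |  |
| Saturday's | 0.10 M | 1.5 equiv | run made earlier |  |
| Wednesday's | 0.20 M | 1 equiv | run made earlier |  |
| ochre | 0.10 M | 1.00 equiv |  | 450 min |
| green | 0.10 M | 1.00 equiv |  | 50 min |
| teal | 0.10 M | 1.00 equiv |  | 150 min |

| run | time / min | starting material / % | target / % | side product / % | catalyst intermediate A / % |
|---|---|---|---|---|---|
| Tuesday's | 8.00 | 94 | 4 | 0 | 1 |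
| Tuesday's | 20.0 | 88 | 9 | 0 | 2 |
| Tuesday's | 40.0 | 72 | 19 | 6 | 0 |
| Tuesday's | 60.0 | 61 | 27 | 10 | 2 |
| Saturday's | 5.00 | 97 | 4 | 0 | 0 |
| Saturday's | 12.0 | 92 | 5 | 4 | 0 |
| Saturday's | 25.0 | 84 | 9 | 1 | 3 |
| Saturday's | 60.0 | 63 | 28 | 11 | 0 |
| Wednesday's | 15.0 | 86 | 9 | 3 | 3 |
| Wednesday's | 30.0 | 72 | 18 | 10 | 2 |
| Wednesday's | 50.0 | 53 | 26 | 20 | 0 |
| Wednesday's | 60.0 | 46 | 31 | 26 | 2 |

(standard deviation of a reading: 1.5 percentage points)

- percent here means starting material units held: one side product counts as two

* which of these there is most of at the end, counted by the starting material in it, ochre (catalyst intermediate A / side product / starting material / target)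
* which of these there is most of at the end, counted by the starting material in it, green (catalyst intermediate A / side product / starting material / target)
* which of these there is most of at the end, counted by the starting material in it, teal (catalyst intermediate A / side product / starting material / target)
* final amount of the leader among these, as a percentage of the starting material charged, in ochre
* final amount of the leader among these, as a percentage of the starting material charged, in green
* final amount of the leader among these, as a percentage of the starting material charged, in teal

Tuesday's side product read 0% at 20.0 min and more, 10%, at 60.0 min, so I took each side product as one starting material joined to one target. By 60.0 min Wednesday's run, at twice the concentration and with 1 equiv of second substrate against Tuesday's 0.67 equiv, had turned more of its charge through the catalyst than Tuesday's, by a factor of 1.38. As a working assumption I took the making of target as pseudo-first-order, γs, with s the fraction of starting material left. Tuesday's readings gave γ = 0.00663 min⁻¹. I took the loss of target as λsp, with p the target fraction; Wednesday's readings, scaled to 0.10 M, gave λ = 0.00957 min⁻¹. Since s stands in both rates, they balance at one target level, the balance level p* = γ/λ, which I reckoned as 69.2%.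

The forecast named target at 80% for ochre, starting material at 67% for green and target at 68% for teal, holding that “Side-product flux rises about fourfold, so it scales with A×SM.” My reckoning differed: the forecast's ochre figure stood above p*.

The flasks gave target at 53.7% in ochre, starting material at 67.9% in green and target at 45.1% in teal, so the forecast was 26 percentage points high on ochre and 23 points high on teal.

    starting material + target → side product (k = 0.0940 M⁻¹ min⁻¹)
    catalyst intermediate A → free catalyst + target (k = 1.40 min⁻¹)
    second substrate + free catalyst ⇌ catalyst intermediate B (K = 27.0 M⁻¹, k = 25.0 M⁻¹ min⁻¹)
    2 catalyst intermediate B ⇌ resting dimer (K = 1200 M⁻¹, k = 60.0 M⁻¹ min⁻¹)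
    starting material + free catalyst ⇌ catalyst intermediate A (K = 100 M⁻¹, k = 14.0 M⁻¹ min⁻¹)
    catalyst intermediate B → free catalyst + second product (k = 11.0 min⁻¹)

Ochre's target finished below p*, beside 46.2% in side product. For the neighbour of ochre charged with 0.25 mol% of free catalyst, I scaled γ with the loading, which put p* at 17.3%. That neighbour ended at 450 min with 23% of its starting material still there, unbound, 57.0% in side product and target at 20.0%, higher than that p*.

The runs stem from a simulated flask from invented constants, and the scatter is random.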